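**Retrosynthetic overview**
- Target 10 is C2-symmetric and is cut at the central C15=C15' double bond. Both halves come from one C20 aldehyde, (R)-α-retinal 8, by reductive carbonyl homocoupling, in which one formyl carbon reacts as a titanium ketyl (reversed polarity) with the formyl carbon of a second molecule.
- 8 comes from nitrile 6 by partial reduction; 6 comes from C15 aldehyde 4 and C5 phosphonate 5 (C11=C12 olefination).
- 4 comes from (R)-α-ionone 1 and the C2 formylolefination reagent 2 (C9=C10 olefination).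
- No ring is formed in the route. The ε-ring and its C6 stereocentre are bought with 1 and carried unchanged; both stereocentres of 10 are C6 of 1.

Assumption: (R)-(+)-α-ionone 1 (≥98% ee) is taken as commercial, sold in bulk as the fermentation-derived natural flavour ionone. Carotenoid numbering is used for positions (C6 ring stereocentre, C15 chain terminus).

**Step 1**
Reactants: 1 (R)-α-ionone, (3E)-4-[(1R)-2,6,6-trimethylcyclohex-2-en-1-yl]but-3-en-2-one; 2 diethyl [(E)-2-(cyclohexylamino)ethenyl]phosphonate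
Product: 4 (2E,4E)-3-methyl-5-[(1R)-2,6,6-trimethylcyclohex-2-en-1-yl]penta-2,4-dienal, via N-cyclohexyl aldimine 3 (not isolated)
Conditions: 2 (1.5 equiv), NaH (1.4 equiv), THF, 0 °C → rt; then 1, rt; then (CO2H)2, H2O/toluene, rt; SiO2 chromatography (removes 9Z isomer)
Reagents that add atoms: 2 diethyl [(E)-2-(cyclohexylamino)ethenyl]phosphonate, CCOP(=O)(OCC)/C=C/NC1CCCCC1; water, O
Why: Nagata formylolefination (a Horner–Wadsworth–Emmons reaction of the preformed sodium aza-enolate of 2) adds to the ketone and expels diethyl phosphate to give the conjugated aldimine, mainly 9E, which mild oxalic acid hydrolysis turns into the enal; no free NaH meets the ketone, so the C6–H is not removed and C6 stays R.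

**Step 2**
Reactants: 4 (2E,4E)-3-methyl-5-[(1R)-2,6,6-trimethylcyclohex-2-en-1-yl]penta-2,4-dienal; 5 diethyl [(2E)-3-cyano-2-methylprop-2-en-1-yl]phosphonate (commercial E/Z mixture, drawn E)
Product: 6 (2E,4E,6E,8E)-3,7-dimethyl-9-[(1R)-2,6,6-trimethylcyclohex-2-en-1-yl]nona-2,4,6,8-tetraenenitrile
Conditions: 5 (1.3 equiv), NaH, THF, 0 °C; then 4, 0 °C → rt; SiO2 chromatography (removes 13Z isomer)
Reagents that add atoms: 5 diethyl [(2E)-3-cyano-2-methylprop-2-en-1-yl]phosphonate, CCOP(=O)(OCC)C/C(C)=C/C#N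
Why: Horner–Wadsworth–Emmons olefination with the standard retinoid C5 phosphonate reacts at the carbon next to phosphorus and gives the new C11=C12 bond E, with 13E as the major isomer; the stabilised anion is too weakly basic to touch C6, and no stereocentre is formed.

**Step 3**
Reactants: 6 (2E,4E,6E,8E)-3,7-dimethyl-9-[(1R)-2,6,6-trimethylcyclohex-2-en-1-yl]nona-2,4,6,8-tetraenenitrile
Product: 8 (2E,4E,6E,8E)-3,7-dimethyl-9-[(1R)-2,6,6-trimethylcyclohex-2-en-1-yl]nona-2,4,6,8-tetraenal, via N-diisobutylalumanyl aldimine 7 (not isolated)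
Conditions: i-Bu2AlH (1.5 equiv), hexane/Et2O, −78 → −40 °C; then wet SiO2, 0 °C; dark, Ar
Reagents that add atoms: water, O
Why: Partial reduction of a nitrile with i-Bu2AlH stops at the N-aluminated aldimine at low temperature, and hydrolysis then gives the aldehyde (the usual last step of retinal syntheses) without affecting the polyene geometry or C6.

**Step 4**
Reactants: 8 (2E,4E,6E,8E)-3,7-dimethyl-9-[(1R)-2,6,6-trimethylcyclohex-2-en-1-yl]nona-2,4,6,8-tetraenal (two molecules)
Product: 10 (6R,6'R)-ε,ε-carotene (all-E), via titanium pinacolate 9 (not isolated)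
Conditions: TiCl3(DME)1.5 (4 equiv), Zn–Cu couple (12 equiv), DME, reflux 2 h; then 8, rt → reflux, Ar, dark; filter (SiO2 pad); heptane, reflux; crystallize
Reagents that add atoms: none
Why: In this McMurry coupling zerovalent titanium transfers an electron to the formyl group, so C15, normally electrophilic, reacts as a titanium ketyl (a reversed-polarity formyl synthon) with the equally electrophilic C15 of a second molecule, and the titanium pinacolate is then deoxygenated to the C15=C15' alkene; retinal to β-carotene is the textbook case of this reaction, the 15Z isomer goes to all-E on heating in heptane, no stereocentre is formed and both C6 centres stay R.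

**Compound list**
1 | (R)-α-ionone, (3E)-4-[(1R)-2,6,6-trimethylcyclohex-2-en-1-yl]but-3-en-2-one | CC(=O)/C=C/[C@H]1C(C)=CCCC1(C)C | starting material
2 | diethyl [(E)-2-(cyclohexylamino)ethenyl]phosphonate | CCOP(=O)(OCC)/C=C/NC1CCCCC1 | starting material
3 | (1E,2E,4E)-N-cyclohexyl-3-methyl-5-[(1R)-2,6,6-trimethylcyclohex-2-en-1-yl]penta-2,4-dien-1-imine | C1CCCCC1/N=C/C=C(C)/C=C/[C@H]2C(C)=CCCC2(C)C | intermediate
4 | (2E,4E)-3-methyl-5-[(1R)-2,6,6-trimethylcyclohex-2-en-1-yl]penta-2,4-dienal | O=C/C=C(C)/C=C/[C@H]1C(C)=CCCC1(C)C | intermediate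
5 | diethyl [(2E)-3-cyano-2-methylprop-2-en-1-yl]phosphonate | CCOP(=O)(OCC)C/C(C)=C/C#N | starting material
6 | (2E,4E,6E,8E)-3,7-dimethyl-9-[(1R)-2,6,6-trimethylcyclohex-2-en-1-yl]nona-2,4,6,8-tetraenenitrile | N#C/C=C(C)/C=C/C=C(C)/C=C/[C@H]1C(C)=CCCC1(C)C | intermediate
7 | N-(diisobutylalumanyl) aldimine of 8, all-E chain, (R) at C6 | CC(C)C[Al](CC(C)C)/N=C/C=C(C)/C=C/C=C(C)/C=C/[C@H]1C(C)=CCCC1(C)C | intermediate
8 | (R)-α-retinal, (2E,4E,6E,8E)-3,7-dimethyl-9-[(1R)-2,6,6-trimethylcyclohex-2-en-1-yl]nona-2,4,6,8-tetraenal | O=C/C=C(C)/C=C/C=C(C)/C=C/[C@H]1C(C)=CCCC1(C)C | intermediate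
9 | titanium 15,15'-pinacolate from two molecules of 8 (cyclic titanium 1,2-diolate, drawn monomeric; diastereomer mixture at C15/C15', both C6 centres R) | O1[Ti]OC(/C=C(C)/C=C/C=C(C)/C=C/[C@H]2C(C)=CCCC2(C)C)C1/C=C(C)/C=C/C=C(C)/C=C/[C@H]3C(C)=CCCC3(C)C | intermediate
10 | (6R,6'R)-ε,ε-carotene, 1,1'-[(1E,3E,5E,7E,9E,11E,13E,15E,17E)-3,7,12,16-tetramethyloctadeca-1,3,5,7,9,11,13,15,17-nonaene-1,18-diyl]bis[(1R)-2,6,6-trimethylcyclohex-2-ene] | CC1=CCCC(C)(C)[C@H]1/C=C/C(C)=C/C=C/C(C)=C/C=C/C=C(C)/C=C/C=C(C)/C=C/[C@H]1C(C)=CCCC1(C)C | target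

**Totals**
Total step count: 4. Longest linear sequence: 4 (1 → 4 → 6 → 8 → 10).

**Steps most likely to fail, with fallbacks**

Step 4 (McMurry homocoupling) is the riskiest. Hot low-valent titanium can over-reduce or scramble a polyenal, and the 15E/15Z mixture has to be driven to all-E. The fallback sets out from 8 and comes back at 10, and separates bond formation from deoxygenation while keeping the ketyl coupling. Pinacol coupling of 8 with Cp2TiCl (trivalent titanium, made from Cp2TiCl2 and Zn in THF at rt) gives the 15,15'-dihydro-(6R,6'R)-ε,ε-carotene-15,15'-diol F1. 1,1'-Thiocarbonyldiimidazole (DMAP, toluene, 60 °C) converts it into the cyclic 15,15'-thiocarbonate F2. Corey–Winter elimination with 1,3-dimethyl-2-phenyl-1,3,2-diazaphospholidine (THF, 40 °C) then gives 10, followed by the same thermal isomerisation and crystallisation.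

Step 1 (formylolefination) is second. The aza-enolate of 2 is more basic than an ordinary phosphonate anion, so it could enolise the methyl ketone, erode the ee at C6 or give a poor 9E/9Z ratio; the ee of 4 is checked by chiral GC. The fallback sets out from 1 and comes back at 4. Horner–Wadsworth–Emmons reaction of 1 with diethyl cyanomethylphosphonate (NaH, THF) gives (2E,4E)-3-methyl-5-[(1R)-2,6,6-trimethylcyclohex-2-en-1-yl]penta-2,4-dienenitrile F3. Reduction with i-Bu2AlH (−78 °C, then wet SiO2) gives 4, at the cost of one extra step.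

Step 2 (C5 olefination) is third. It can give a poor 13E/13Z ratio or a difficult separation. The fallback sets out from 4 and comes back at 6, building the same chain as C3 + C2. Aldol condensation of 4 with acetone (aq. NaOH, rt) gives (3E,5E,7E)-6-methyl-8-[(1R)-2,6,6-trimethylcyclohex-2-en-1-yl]octa-3,5,7-trien-2-one F4. Horner–Wadsworth–Emmons reaction of F4 with diethyl cyanomethylphosphonate (NaH, THF) then gives 6.

**Further compounds**
F1 | step 4 | 15,15'-dihydro-(6R,6'R)-ε,ε-carotene-15,15'-diol (mainly dl at C15/C15') | OC(/C=C(C)/C=C/C=C(C)/C=C/[C@H]1C(C)=CCCC1(C)C)C(O)/C=C(C)/C=C/C=C(C)/C=C/[C@H]2C(C)=CCCC2(C)C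
F2 | step 4 | cyclic 15,15'-thiocarbonate of F1 (4,5-disubstituted 1,3-dioxolane-2-thione) | S=C1OC(/C=C(C)/C=C/C=C(C)/C=C/[C@H]2C(C)=CCCC2(C)C)C(O1)/C=C(C)/C=C/C=C(C)/C=C/[C@H]3C(C)=CCCC3(C)C
F3 | step 1 | (2E,4E)-3-methyl-5-[(1R)-2,6,6-trimethylcyclohex-2-en-1-yl]penta-2,4-dienenitrile | N#C/C=C(C)/C=C/[C@H]1C(C)=CCCC1(C)C
F4 | step 2 | (3E,5E,7E)-6-methyl-8-[(1R)-2,6,6-trimethylcyclohex-2-en-1-yl]octa-3,5,7-trien-2-one | CC(=O)/C=C/C=C(C)/C=C/[C@H]1C(C)=CCCC1(C)C
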